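**Retrosynthetic overview**

1. The (2R)-hemiketal is obtained last, by crystallisation-induced asymmetric transformation of the racemic hemiketal, which itself arises by neutral hydrogenolysis of a 2H-chromen-2-ol carrying C4 as a benzyl enol ether.
2. The C2–CH2(pyranone) bond comes from adding the C6-methyl dianion of 4-hydroxy-6-methyl-2H-pyran-2-one to the lactone carbonyl of a 4,7-bis(benzyloxy)coumarin, so C2 is carried at the carboxyl oxidation level until then.
3. Key disconnection C4–C4a: intramolecular Friedel–Crafts acylation of an aryl hydrogen malonate made in the same pot from 5-(3-methylbutyl)resorcinol. The enabling feature is that ring A is a C2v-symmetric 5-alkylresorcinol: either OH can become O1, and the malonyl carboxyl C4, held through O1–C2–C3, then faces C4a, which is ortho to O1 and to the alkyl-bearing C5 and para to the remaining 7-OH.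
4. Ring order: ring A is bought as an arene (side chain by copper-catalysed sp3–sp3 coupling), ring B is closed in the key step as a 4-hydroxycoumarin, the pyranone ring is bought intact, and the hemiketal form of ring B is generated last.

Key step: step 3

Assumption: the C2 hemiketal epimerises through its ring-opened 1,3-diketone only under acid or base catalysis and is configurationally stable in neutral media, and the amine enantiomer whose salt with the (R)-hemiketal is the less soluble diastereomer is assigned by a test crystallisation.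

**Route**

Step 1
Reactants: 1 1-(bromomethyl)-3,5-dimethoxybenzene; 2 isobutylmagnesium bromide
Product: 3 1,3-dimethoxy-5-(3-methylbutyl)benzene
Conditions: 2 (1.3 equiv), Li2CuCl4 (3 mol %), THF, −20 °C → rt
Reagents that add atoms: none
Why: Copper-catalysed sp3–sp3 cross-coupling of a primary alkyl Grignard reagent with a benzylic bromide should install the 3-methylbutyl chain in one operation.

Step 2
Reactants: 3 1,3-dimethoxy-5-(3-methylbutyl)benzene
Product: 4 5-(3-methylbutyl)benzene-1,3-diol
Conditions: BBr3 (2.5 equiv), CH2Cl2, −78 °C → rt; then H2O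
Reagents that add atoms: none
Why: BBr3 cleavage of both aryl methyl ethers (borate formation, bromide attack on methyl) is the standard route from dimethyl ethers to 5-alkylresorcinols.

Step 3
Reactants: 4 5-(3-methylbutyl)benzene-1,3-diol; 5 2,2-dimethyl-1,3-dioxane-4,6-dione (isopropylidene malonate)
Product: 7 4,7-dihydroxy-5-(3-methylbutyl)-2H-chromen-2-one, via aryl hydrogen malonate 6 (not isolated)
Conditions: 5 (1.05 equiv), toluene, 95 °C (acetone distilled off); evaporate; P2O5/MeSO3H (1:10 w/w), 70 °C; ice-water
Reagents that add atoms: none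
Why: Isopropylidene malonate acylates one of the two equivalent hydroxyls of the C2v-symmetric diol 4 with loss of acetone, installing O1–C2–C3–C4 as an aryl hydrogen malonate with C2 at the carboxyl level; in P2O5/MeSO3H the free carboxyl C4 is activated as a mixed anhydride or acylium ion and attacks C4a in an intramolecular Friedel–Crafts acylation, after which the chromane-2,4-dione enolises to the 4-hydroxycoumarin. The closest known reaction type is the two-stage synthesis of 4-hydroxycoumarins from phenols, isopropylidene malonate and P2O5/MeSO3H, established for resorcinol itself. Ring B is closed in a 6-exo-trig mode (C4a adds to the trigonal C4, whose C=O lies outside the new ring). No stereocentre is formed. The step needs regioselection between C4a and C8, the two carbons ortho to the acylated oxygen: C4a is para to the free 7-OH and ortho to the alkyl group, the position at which Pechmann, Gattermann and Hoesch reactions of 5-alkylresorcinols occur, whereas C8 is buttressed between two oxygen substituents; the symmetry of 4 removes any question of which hydroxyl is acylated.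

Step 4
Reactants: 7 4,7-dihydroxy-5-(3-methylbutyl)-2H-chromen-2-one
Product: 8 4,7-bis(benzyloxy)-5-(3-methylbutyl)-2H-chromen-2-one
Conditions: BnOH (2.4 equiv), PPh3, DIAD, THF, 0 °C → rt
Reagents that add atoms: benzyl alcohol OCc1ccccc1
Why: Mitsunobu etherification of the two acidic hydroxyls (the vinylogous-acid 4-OH and the 7-phenol) should cap both as benzyl ethers and, unlike benzyl halide/base alkylation, avoid C3-benzylation of the 4-hydroxycoumarin.

Step 5
Reactants: 8 4,7-bis(benzyloxy)-5-(3-methylbutyl)-2H-chromen-2-one; 9 4-hydroxy-6-methyl-2H-pyran-2-one (triacetic acid lactone)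
Product: 11 rac-4,7-bis(benzyloxy)-2-[(4-hydroxy-2-oxo-2H-pyran-6-yl)methyl]-5-(3-methylbutyl)-2H-chromen-2-ol, via dilithio pyranone dianion 10 (not isolated)
Conditions: 9 (2.2 equiv), LiN(iPr)2 (4.5 equiv), THF–DMPU, −78 °C; then 8, −78 → −30 °C; AcOH quench at −78 °C, pH 7 buffer
Reagents that add atoms: none
Why: In a Claisen-type acylation the C6-methyl carbanion of dianion 10 adds to the lactone carbonyl C2 (C4 is a deactivated vinylogous carbonate position shielded by the peri alkyl group), the tetrahedral alkoxide opens to the phenoxide and the new doubly activated ketone is enolised at once so that only one addition occurs, and on neutral quench the hydroxy-enone recloses to the cyclic hemiketal, whose C2 centre is formed without control here (racemic) and is set in step 7.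

Step 6
Reactants: 11 rac-4,7-bis(benzyloxy)-2-[(4-hydroxy-2-oxo-2H-pyran-6-yl)methyl]-5-(3-methylbutyl)-2H-chromen-2-ol
Product: 12 rac-2,7-dihydroxy-2-[(4-hydroxy-2-oxo-2H-pyran-6-yl)methyl]-5-(3-methylbutyl)-2,3-dihydro-4H-chromen-4-one
Conditions: H2 (1 atm), 10% Pd/C, EtOAc–THF, rt
Reagents that add atoms: none
Why: Neutral hydrogenolysis should remove the aryl benzyl ether and the benzyl enol ether, the liberated C4 enol ketonises, and the resulting 1-(2-hydroxyaryl)-1,3-diketone is expected to rest as its cyclic hemiketal by ring–chain tautomerism, still racemic at C2.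

Step 7
Reactants: 12 rac-2,7-dihydroxy-2-[(4-hydroxy-2-oxo-2H-pyran-6-yl)methyl]-5-(3-methylbutyl)-2,3-dihydro-4H-chromen-4-one
Product: 13 N,N-dimethyl-1-phenylethanaminium 6-{[(2R)-2,7-dihydroxy-5-(3-methylbutyl)-4-oxo-3,4-dihydro-2H-chromen-2-yl]methyl}-2-oxo-2H-pyran-4-olate
Conditions: N,N-dimethyl-1-phenylethan-1-amine (1.0 equiv) of the handedness that deposits the (2R)-hemiketal salt, i-PrOAc–MeOH, 45 → 5 °C, slurry ageing, filtration
Reagents that add atoms: N,N-dimethyl-1-phenylethan-1-amine CC(N(C)C)c1ccccc1
Why: This is a crystallisation-induced asymmetric transformation (dynamic diastereomeric salt resolution) in which the tertiary amine forms a salt with the acidic pyranone OH and, as a base, keeps the two C2 epimers in equilibrium through the ring-opened diketone while the less soluble (R)-hemiketal·ammonium salt leaves the solution, so that C2 is set under thermodynamic control by the lattice of the chiral ammonium salt.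

Step 8
Reactants: 13 N,N-dimethyl-1-phenylethanaminium 6-{[(2R)-2,7-dihydroxy-5-(3-methylbutyl)-4-oxo-3,4-dihydro-2H-chromen-2-yl]methyl}-2-oxo-2H-pyran-4-olate
Product: 14 (2R)-2,7-dihydroxy-2-[(4-hydroxy-2-oxo-2H-pyran-6-yl)methyl]-5-(3-methylbutyl)-2,3-dihydro-4H-chromen-4-one
Conditions: EtOAc / 0.5 M aq. HCl (1.05 equiv), 0 °C; dry, concentrate below 25 °C
Reagents that add atoms: none
Why: Protonation of the pyranonate in a cold two-phase system should partition the amine into water as its hydrochloride and the neutral target into ethyl acetate, under conditions where neither base-mediated ring opening nor acid-mediated dehydration to the chromone is expected, so C2 is not scrambled.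

**Compound list**

1 | 1-(bromomethyl)-3,5-dimethoxybenzene | COc1cc(CBr)cc(OC)c1 | starting material
2 | isobutylmagnesium bromide | CC(C)C[Mg]Br | starting material
3 | 1,3-dimethoxy-5-(3-methylbutyl)benzene | COc1cc(CCC(C)C)cc(OC)c1 | intermediate
4 | 5-(3-methylbutyl)benzene-1,3-diol | CC(C)CCc1cc(O)cc(O)c1 | intermediate
5 | 2,2-dimethyl-1,3-dioxane-4,6-dione | CC1(C)OC(=O)CC(=O)O1 | starting material
6 | 3-[3-hydroxy-5-(3-methylbutyl)phenoxy]-3-oxopropanoic acid | CC(C)CCc1cc(O)cc(OC(=O)CC(=O)O)c1 | intermediate
7 | 4,7-dihydroxy-5-(3-methylbutyl)-2H-chromen-2-one | CC(C)CCc1cc(O)cc2oc(=O)cc(O)c12 | intermediate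
8 | 4,7-bis(benzyloxy)-5-(3-methylbutyl)-2H-chromen-2-one | CC(C)CCc1cc(OCc2ccccc2)cc2oc(=O)cc(OCc3ccccc3)c12 | intermediate
9 | 4-hydroxy-6-methyl-2H-pyran-2-one | Cc1cc(O)cc(=O)o1 | starting material
10 | dilithium 6-methanidyl-2-oxo-2H-pyran-4-olate | [Li+].[Li+].[CH2-]c1cc([O-])cc(=O)o1 | intermediate
11 | rac-4,7-bis(benzyloxy)-2-[(4-hydroxy-2-oxo-2H-pyran-6-yl)methyl]-5-(3-methylbutyl)-2H-chromen-2-ol | CC(C)CCc1cc(OCc2ccccc2)cc2c1C(OCc1ccccc1)=CC(O)(Cc1cc(O)cc(=O)o1)O2 | intermediate
12 | rac-2,7-dihydroxy-2-[(4-hydroxy-2-oxo-2H-pyran-6-yl)methyl]-5-(3-methylbutyl)-2,3-dihydro-4H-chromen-4-one | CC(C)CCc1cc(O)cc2c1C(=O)CC(O)(Cc1cc(O)cc(=O)o1)O2 | intermediate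
13 | N,N-dimethyl-1-phenylethanaminium 6-{[(2R)-2,7-dihydroxy-5-(3-methylbutyl)-4-oxo-3,4-dihydro-2H-chromen-2-yl]methyl}-2-oxo-2H-pyran-4-olate (the amine, a single enantiomer, is drawn without its configuration throughout) | CC(C)CCc1cc(O)cc2c1C(=O)C[C@@](O)(Cc1cc([O-])cc(=O)o1)O2.CC([NH+](C)C)c1ccccc1 | intermediate
14 | (2R)-2,7-dihydroxy-2-[(4-hydroxy-2-oxo-2H-pyran-6-yl)methyl]-5-(3-methylbutyl)-2,3-dihydro-4H-chromen-4-one | CC(C)CCc1cc(O)cc2c1C(=O)C[C@@](O)(Cc1cc(O)cc(=O)o1)O2 | target

**Step count and risks**

Total step count: 8. Longest linear sequence: 8 steps (1 → 3 → 4 → 7 → 8 → 11 → 12 → 13 → 14).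

Steps most likely to fail:

1. Step 7. The two diastereomeric salts may not differ enough in solubility (oiling out, or co-crystallisation as a solid solution), or the epimerisation in the mother liquor may be too slow to funnel the material. The fallback sets out from 12: exhaustive silylation (Et3SiOTf, 2,6-lutidine, CH2Cl2, −78 °C) should give racemic 5-(3-methylbutyl)-2-({2-oxo-4-[(triethylsilyl)oxy]-2H-pyran-6-yl}methyl)-2,7-bis[(triethylsilyl)oxy]-2,3-dihydro-4H-chromen-4-one F6, in which C2 is a configurationally stable mixed silyl ketal. The enantiomers are separated by preparative supercritical-fluid chromatography on a polysaccharide chiral stationary phase to give the (2S)-configured silyl ether F7 (the descriptor changes because O–Si outranks O–aryl; the spatial arrangement is that of the target). HF·pyridine buffered with pyridine (THF, 0 °C) then removes the three silyl groups, and the route is rejoined at 14.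

2. Step 5. The dianion may add at C4 with loss of benzyl alcoholate instead of at the lactone carbonyl, proton transfer from the ring-opened product may quench the nucleophile, or the adduct may dehydrate towards a chromone on work-up. The fallback sets out from 8: ring-opening aminolysis with Me2AlN(OMe)Me (from AlMe3 and MeNH(OMe)·HCl, CH2Cl2, 0 °C) should give (2E)-3-(benzyloxy)-3-[4-(benzyloxy)-2-hydroxy-6-(3-methylbutyl)phenyl]-N-methoxy-N-methylprop-2-enamide F3. Its phenol is capped at once (t-BuMe2SiCl, imidazole, DMF) as (2E)-3-(benzyloxy)-3-[4-(benzyloxy)-2-{[tert-butyl(dimethyl)silyl]oxy}-6-(3-methylbutyl)phenyl]-N-methoxy-N-methylprop-2-enamide F4. Acylation of dianion 10 by this amide (THF, −78 °C) cannot expel a phenoxide and should stop at the chelated tetrahedral adduct, giving on work-up (3E)-4-(benzyloxy)-4-[4-(benzyloxy)-2-{[tert-butyl(dimethyl)silyl]oxy}-6-(3-methylbutyl)phenyl]-1-(4-hydroxy-2-oxo-2H-pyran-6-yl)but-3-en-2-one F5. Bu4NF buffered with AcOH (THF, 0 °C) frees the phenol, which recloses onto the ketone, and the route is rejoined at 11.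

3. Step 3. Ring closure may occur at C8 instead of C4a (wrong regiochemistry), both hydroxyls may be acylated, or the acidic medium may cause sulfonation or decarboxylation of the malonate. The fallback sets out from 3: Friedel–Crafts acetylation (AcCl, AlCl3, CH2Cl2, 0 °C) at the position para to one methoxy group and ortho to the alkyl chain should give 1-[2,4-dimethoxy-6-(3-methylbutyl)phenyl]ethan-1-one F1. BBr3 (CH2Cl2, −78 °C → rt) then gives 1-[2,4-dihydroxy-6-(3-methylbutyl)phenyl]ethan-1-one F2. Claisen condensation with diethyl carbonate and lactonisation (NaH in excess, toluene, reflux) closes the 4-hydroxycoumarin through the C2–C3 and O1–C2 bonds, and the route is rejoined at 7.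

**Further compounds**

F1 | step 3 | 1-[2,4-dimethoxy-6-(3-methylbutyl)phenyl]ethan-1-one | COc1cc(CCC(C)C)c(C(C)=O)c(OC)c1
F2 | step 3 | 1-[2,4-dihydroxy-6-(3-methylbutyl)phenyl]ethan-1-one | CC(=O)c1c(O)cc(O)cc1CCC(C)C
F3 | step 5 | (2E)-3-(benzyloxy)-3-[4-(benzyloxy)-2-hydroxy-6-(3-methylbutyl)phenyl]-N-methoxy-N-methylprop-2-enamide | CON(C)C(=O)/C=C(/OCc1ccccc1)c1c(O)cc(OCc2ccccc2)cc1CCC(C)C
F4 | step 5 | (2E)-3-(benzyloxy)-3-[4-(benzyloxy)-2-{[tert-butyl(dimethyl)silyl]oxy}-6-(3-methylbutyl)phenyl]-N-methoxy-N-methylprop-2-enamide | CON(C)C(=O)/C=C(/OCc1ccccc1)c1c(O[Si](C)(C)C(C)(C)C)cc(OCc2ccccc2)cc1CCC(C)C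
F5 | step 5 | (3E)-4-(benzyloxy)-4-[4-(benzyloxy)-2-{[tert-butyl(dimethyl)silyl]oxy}-6-(3-methylbutyl)phenyl]-1-(4-hydroxy-2-oxo-2H-pyran-6-yl)but-3-en-2-one | O=C(Cc1cc(O)cc(=O)o1)/C=C(/OCc1ccccc1)c1c(O[Si](C)(C)C(C)(C)C)cc(OCc2ccccc2)cc1CCC(C)C
F6 | step 7 | rac-5-(3-methylbutyl)-2-({2-oxo-4-[(triethylsilyl)oxy]-2H-pyran-6-yl}methyl)-2,7-bis[(triethylsilyl)oxy]-2,3-dihydro-4H-chromen-4-one | CC[Si](CC)(CC)Oc1cc(CCC(C)C)c2C(=O)CC(O[Si](CC)(CC)CC)(Cc3cc(O[Si](CC)(CC)CC)cc(=O)o3)Oc2c1
F7 | step 7 | (2S)-5-(3-methylbutyl)-2-({2-oxo-4-[(triethylsilyl)oxy]-2H-pyran-6-yl}methyl)-2,7-bis[(triethylsilyl)oxy]-2,3-dihydro-4H-chromen-4-one | CC(C)CCc1cc(O[Si](CC)(CC)CC)cc2c1C(=O)C[C@@](O[Si](CC)(CC)CC)(Cc1cc(O[Si](CC)(CC)CC)cc(=O)o1)O2
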